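Solid substrate was the entry I booked, mole by mole, through the earlier runs.

| setting | autumn | midnight | winter | flask |
|---|---|---|---|---|
| solid substrate | 0.14 M | 0.22 M | 0.10 M | 0.10 M |
| reagent | 0.18 M | 0.18 M | 0.090 M | 0.180 M |
| initiator | 10 mM | 10 mM | 10 mM | 10 mM |
| remark | run made earlier | run made earlier | run made earlier |  |
| time |  |  |  | 20 h |

| run | time / h | solid substrate / % | product / % |
|---|---|---|---|
| autumn | 3.00 | 86 | 4 |
| autumn | 6.00 | 79 | 15 |
| autumn | 10.0 | 66 | 24 |
| autumn | 15.0 | 58 | 27 |
| autumn | 20.0 | 47 | 34 |
| autumn | 25.0 | 39 | 32 |
| midnight | 1.33 | 94 | 1 |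
| midnight | 4.00 | 94 | 8 |
| midnight | 6.00 | 89 | 8 |
| midnight | 10.0 | 81 | 16 |
| midnight | 15.0 | 72 | 18 |
| midnight | 20.0 | 64 | 19 |
| midnight | 25.0 | 62 | 23 |
| winter | 2.00 | 89 | 5 |
| winter | 4.00 | 81 | 21 |
| winter | 6.00 | 71 | 21 |
| winter | 12.0 | 44 | 34 |
| winter | 25.0 | 22 | 44 |

(each reading ± 2 percentage points)

- part of the solid substrate that has reacted (what has only dissolved counts as not reacted) at 20 h
- share of the unused reagent that is free and not bound as idle adduct, at 20 h

- solid, in amounts per volume of the solution: solid substrate
- at the start none of the solid substrate is in solution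
- what has only dissolved of solid substrate counts as not reacted
- the earlier runs do not show how much of reagent is bound; that part of a forecast is a guess

I booked solid substrate that had left the solid in one of two entries: reacted, read as product, or dissolved, which counts as not reacted. So I closed the mass balance at 20.0 h, in percent of the charge, with the dissolved entry taken by difference:

autumn: solid substrate 47% + product 34% + dissolved 19.0%

midnight: solid substrate 64% + product 19% + dissolved 17.0%

I booked the product line as reacted and turned it into molarity:

c(product): autumn 0.0476 M, midnight 0.0418 M

These two readings lay close together although the solid charges differed. Winter, with half the reagent of autumn and a different solid charge, read 0.0440 M at 25.0 h. I therefore carried the mean of autumn and midnight at 20.0 h as the product load L, the molarity of product read at that time with 10 mM of initiator and 0.180 M of reagent: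

L = 0.0447 M

c = L / c(solid substrate) = 44.7%

The readings do not show how much reagent is bound, so I reckoned no free share.

The forecast gave 73% and 70%, starting from another line of the books: “The amount of solid consumed, in M, nearly coincides across the runs”.

The flask gave 46.1% and 91.1%.

    2 first chain carrier → ended chains B (k = 7.90 × 10⁶ M⁻¹ s⁻¹)
    reagent + first chain carrier ⇌ product + second chain carrier (K = 1.40, k = 2.40 × 10⁷ M⁻¹ h⁻¹)
    2 second chain carrier → ended chains A (k = 5.00 × 10⁶ M⁻¹ s⁻¹)
    reagent + by-product ⇌ idle adduct, settled at all times (K = 6.80 M⁻¹)
    starting material + second chain carrier → by-product + first chain carrier (k = 1.20 × 10⁶ M⁻¹ h⁻¹)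
    initiator → 2 initiating radical (k = 0.260 h⁻¹)
    solid substrate ⇌ starting material, rate k7*(cs7 - [starting material]) while solid is left; crystals form when [starting material] > cs7 (solubility = 42.0 mM, k = 0.130 h⁻¹)
    starting material + initiating radical → capped initiator + first chain carrier (k = 2.40 × 10⁷ M⁻¹ h⁻¹)

The flask's c stood 1.4 percentage points above my figure from L. When I scaled L by the root of the initiator charge, it gave 58.3% for the neighbouring flask with 0.017 M of initiator, whose c stood at 55.7%. In the flask itself, by 10.0 h the initiator had fallen to 7.43% of its charge while product reached 31.4%. By 20.0 h the initiator stood at 0.552%, product had gained 14 points, and starting material had climbed from 14.4% to 27.0%.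

All runs are simulated with constants of no real substance.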